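**Plan**
- Retrosynthesis: remove the two silyl ethers, cut the side-chain C=C (Wittig), then the O1–C8a aryl ether of the dioxane ring, then the C2–C3 bond (aldol) and the O4–CH2 bond (Williamson).
- Numbering: O1, C2 (syringyl ring B), C3 (CH2OH), O4, ring A C4a–C8a with C5 OMe and C7 propenal. O1–C8a is an aryl ether ortho to O4, so a C8a bromide taken from 5-bromovanillate can be closed by the C2 hydroxyl without touching C2 or C3.
- Forward: the bromoacetyl imide is joined to the bromophenol (O4–C), and the syn aldol with silylated syringaldehyde joins ring B (C2–C3). Auxiliary reduction and primary silylation follow, then palladium closes the dioxane ring, the only ring made.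
- The C7 ester is then taken through alcohol and aldehyde to the E-enal, and both silyl groups are removed.
- Stereochemistry: both centres come from the (R)-4-benzyl-oxazolidinone-controlled boron syn aldol ((2R,3S) adduct, i.e. the (1S,2S) threo diol). The ring closure retains both, giving the (2S,3S) trans ring; the E-alkene comes from the stabilised ylide.

Key step: step 7

Assumption: the primary hydroxyl is carried as a TIPS ether, not a smaller silyl ether, because a 1,5 O-to-O silyl shift under carbonate would free the primary oxygen, which can also close a six-membered ring onto C8a; all reagents named are taken as purchasable.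

**Route**

Step 1
Reactants: 1 (R)-4-benzyl-2-oxazolidinone; 2 bromoacetyl bromide
Product: 4 (R)-4-benzyl-3-(bromoacetyl)-2-oxazolidinone, via N-lithio oxazolidinone 3 (not isolated)
Conditions: n-BuLi, THF, −78 °C; then 2, −78 → 0 °C
Reagents that add atoms: n-butyllithium, [Li]CCCC (lithium is held only in 3)
Why: N-acylation of the lithiated carbamate by the acyl bromide, which is far more electrophilic than the alkyl bromide, is the standard imide formation and leaves the auxiliary stereocentre untouched.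

Step 2
Reactants: 4 (R)-4-benzyl-3-(bromoacetyl)-2-oxazolidinone; 5 methyl 3-bromo-4-hydroxy-5-methoxybenzoate
Product: 6 methyl 4-{2-[(R)-4-benzyl-2-oxooxazolidin-3-yl]-2-oxoethoxy}-3-bromo-5-methoxybenzoate
Conditions: K2CO3, MeCN, rt
Reagents that add atoms: none
Why: Williamson ether synthesis (SN2) of the phenoxide on the activated alpha-bromo imide under mild carbonate conditions that should spare the imide and the methyl ester.

Step 3
Reactants: 7 syringaldehyde
Product: 8 3,5-dimethoxy-4-(triisopropylsilyloxy)benzaldehyde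
Conditions: TIPSCl, imidazole, DMF, rt
Reagents that add atoms: triisopropylsilyl chloride, CC(C)[Si](Cl)(C(C)C)C(C)C
Why: Phenol silylation; the TIPS ether flanked by two methoxy groups should resist the later borohydride, carbonate and hydride steps and masks the phenol that could otherwise open a quinone methide at C2.

Step 4
Reactants: 6 methyl 4-{2-[(R)-4-benzyl-2-oxooxazolidin-3-yl]-2-oxoethoxy}-3-bromo-5-methoxybenzoate; 8 3,5-dimethoxy-4-(triisopropylsilyloxy)benzaldehyde
Product: 11 (4R)-4-benzyl-3-[(2R,3S)-2-(2-bromo-6-methoxy-4-methoxycarbonylphenoxy)-3-hydroxy-3-(3,5-dimethoxy-4-triisopropylsilyloxyphenyl)propanoyl]-2-oxazolidinone, via Z-dibutylboron enolate 9 (not isolated), via dibutylboron aldolate 10 (not isolated)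
Conditions: Bu2BOTf, i-Pr2NEt, CH2Cl2, −78 → 0 °C; then 8, −78 → 0 °C; pH 7 buffer, MeOH, 30 % H2O2, 0 °C
Reagents that add atoms: dibutylboron triflate, CCCCB(CCCC)OS(=O)(=O)C(F)(F)F (boron is held only in 9 and 10)
Why: Evans syn glycolate aldol: the Z boron enolate reacts through a Zimmerman–Traxler chair with the imide carbonyls dipole-opposed, and the aldehyde approaches the enolate face remote from the benzyl group, which sets C3 (alpha, R here) and C2 (carbinol, S) together as the syn pair.

Step 5
Reactants: 11 the syn aldol adduct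
Product: 12 methyl 3-bromo-4-{[(1S,2S)-1,3-dihydroxy-1-(3,5-dimethoxy-4-triisopropylsilyloxyphenyl)propan-2-yl]oxy}-5-methoxybenzoate
Conditions: NaBH4, THF/H2O (4:1), 0 °C → rt
Reagents that add atoms: none
Why: Borohydride reductive cleavage of the N-acyl oxazolidinone (imide-activated exocyclic carbonyl) gives the primary alcohol and returns the auxiliary, while the methyl benzoate is inert to NaBH4 and no stereocentre is touched.

Step 6
Reactants: 12 the threo diol
Product: 13 methyl 3-bromo-4-{[(1S,2S)-1-hydroxy-1-(3,5-dimethoxy-4-triisopropylsilyloxyphenyl)-3-(triisopropylsilyloxy)propan-2-yl]oxy}-5-methoxybenzoate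
Conditions: TIPSCl, imidazole, DMF, 0 °C → rt
Reagents that add atoms: triisopropylsilyl chloride, CC(C)[Si](Cl)(C(C)C)C(C)C
Why: Selective silylation of the primary hydroxyl over the hindered secondary benzylic one by the bulky chlorosilane, leaving the C2 hydroxyl as the only free nucleophile.

Step 7
Reactants: 13 the threo bromo alcohol
Product: 14 methyl (2S,3S)-5-methoxy-2-[3,5-dimethoxy-4-(triisopropylsilyloxy)phenyl]-3-[(triisopropylsilyloxy)methyl]-2,3-dihydro-1,4-benzodioxine-7-carboxylate
Conditions: Pd(OAc)2 (5 mol %), 2-(di-tert-butylphosphino)-1,1'-binaphthyl (6 mol %), Cs2CO3, toluene, 80 °C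
Reagents that add atoms: none
Why: Pd(OAc)2 is reduced in situ to a monoligated zerovalent palladium species that inserts into the C8a–Br bond; carbonate-assisted exchange of bromide for the C2 alkoxide gives an aryl(alkoxo) complex of divalent palladium, and C–O reductive elimination releases the ether and the catalyst. The closest known reaction type is the Buchwald–Hartwig intramolecular etherification of aryl bromides with secondary alcohols, which is established for 2-substituted 1,4-benzodioxanes. The one ring formed, the six-membered dioxane ring, closes by O1–C8a bond formation as an intramolecular O-arylation, by reductive elimination from a seven-membered palladacycle anchored through O4 ortho to the bromide. No stereocentre is created: neither the C2–O nor the C3–O bond is broken, so the (1S,2S) threo pair of 13 should pass with retention into the (2S,3S) trans ring. Reductive elimination must outpace beta-hydride loss from the benzylic alkoxide, which the bulky electron-rich di-tert-butyl biarylphosphine and the short ortho tether favour; the secondary hydroxyl must also stay the only free one, which the migration-resistant primary TIPS ether secures.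

Step 8
Reactants: 14 the benzodioxane methyl ester
Product: 15 {(2S,3S)-5-methoxy-2-[3,5-dimethoxy-4-(triisopropylsilyloxy)phenyl]-3-[(triisopropylsilyloxy)methyl]-2,3-dihydro-1,4-benzodioxin-7-yl}methanol
Conditions: DIBAL-H, CH2Cl2, −78 → 0 °C; Rochelle salt work-up
Reagents that add atoms: none
Why: Hydride reduction of the aryl ester to the benzylic alcohol; silyl ethers, aryl ethers and both stereocentres are inert to DIBAL-H.

Step 9
Reactants: 15 the benzylic alcohol
Product: 16 (2S,3S)-5-methoxy-2-[3,5-dimethoxy-4-(triisopropylsilyloxy)phenyl]-3-[(triisopropylsilyloxy)methyl]-2,3-dihydro-1,4-benzodioxine-7-carbaldehyde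
Conditions: MnO2, CH2Cl2, rt
Reagents that add atoms: none
Why: Selective MnO2 oxidation of a benzylic alcohol to the aldehyde without over-oxidation or effect on the silyl ethers.

Step 10
Reactants: 16 the aryl aldehyde; 17 (triphenylphosphoranylidene)acetaldehyde
Product: 18 (E)-3-{(2S,3S)-5-methoxy-2-[3,5-dimethoxy-4-(triisopropylsilyloxy)phenyl]-3-[(triisopropylsilyloxy)methyl]-2,3-dihydro-1,4-benzodioxin-7-yl}prop-2-enal
Conditions: 17 (1.2 equiv), toluene, 80 °C
Reagents that add atoms: none
Why: Wittig olefination with the stabilised formyl ylide should give the E-enal under thermodynamic control, with the slight excess of ylide limiting further homologation.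

Step 11
Reactants: 18 the bis-silylated enal
Product: 19 bilagrewin
Conditions: TBAF, AcOH (1:1), THF, 0 °C → rt
Reagents that add atoms: none
Why: Fluoride cleavage of the aryl and the primary Si–O bonds in one operation; the acetic acid buffer keeps the liberated phenoxide and the enal away from basic conditions.

**Compound list**
1 | (R)-4-benzyl-2-oxazolidinone | O=C1N[C@H](Cc2ccccc2)CO1 | starting material
2 | bromoacetyl bromide | O=C(Br)CBr | starting material
3 | N-lithio (R)-4-benzyl-2-oxazolidinone (formed in situ) | O=C1N([Li])[C@H](Cc2ccccc2)CO1 | intermediate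
4 | (R)-4-benzyl-3-(bromoacetyl)-2-oxazolidinone | O=C(CBr)N1[C@H](Cc2ccccc2)COC1=O | intermediate
5 | methyl 3-bromo-4-hydroxy-5-methoxybenzoate | COC(=O)c1cc(Br)c(O)c(OC)c1 | starting material
6 | methyl 4-{2-[(R)-4-benzyl-2-oxooxazolidin-3-yl]-2-oxoethoxy}-3-bromo-5-methoxybenzoate | COC(=O)c1cc(Br)c(OCC(=O)N2[C@H](Cc3ccccc3)COC2=O)c(OC)c1 | intermediate
7 | syringaldehyde | COc1cc(C=O)cc(OC)c1O | starting material
8 | 3,5-dimethoxy-4-(triisopropylsilyloxy)benzaldehyde | COc1cc(C=O)cc(OC)c1O[Si](C(C)C)(C(C)C)C(C)C | intermediate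
9 | Z-dibutylboron enolate of 6 (formed in situ) | COC(=O)c1cc(Br)c(O/C=C(\OB(CCCC)CCCC)N2[C@H](Cc3ccccc3)COC2=O)c(OC)c1 | intermediate
10 | dibutylboron aldolate of 11 (formed in situ) | COc1cc([C@H](OB(CCCC)CCCC)[C@H](C(=O)N2[C@H](Cc3ccccc3)COC2=O)Oc4c(Br)cc(C(=O)OC)cc4OC)cc(OC)c1O[Si](C(C)C)(C(C)C)C(C)C | intermediate
11 | (4R)-4-benzyl-3-[(2R,3S)-2-(2-bromo-6-methoxy-4-methoxycarbonylphenoxy)-3-hydroxy-3-(3,5-dimethoxy-4-triisopropylsilyloxyphenyl)propanoyl]-2-oxazolidinone | COc1cc([C@H](O)[C@H](C(=O)N2[C@H](Cc3ccccc3)COC2=O)Oc4c(Br)cc(C(=O)OC)cc4OC)cc(OC)c1O[Si](C(C)C)(C(C)C)C(C)C | intermediate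
12 | methyl 3-bromo-4-{[(1S,2S)-1,3-dihydroxy-1-(3,5-dimethoxy-4-triisopropylsilyloxyphenyl)propan-2-yl]oxy}-5-methoxybenzoate | COc1cc([C@H](O)[C@H](CO)Oc2c(Br)cc(C(=O)OC)cc2OC)cc(OC)c1O[Si](C(C)C)(C(C)C)C(C)C | intermediate
13 | methyl 3-bromo-4-{[(1S,2S)-1-hydroxy-1-(3,5-dimethoxy-4-triisopropylsilyloxyphenyl)-3-(triisopropylsilyloxy)propan-2-yl]oxy}-5-methoxybenzoate | COc1cc([C@H](O)[C@H](CO[Si](C(C)C)(C(C)C)C(C)C)Oc2c(Br)cc(C(=O)OC)cc2OC)cc(OC)c1O[Si](C(C)C)(C(C)C)C(C)C | intermediate
14 | methyl (2S,3S)-5-methoxy-2-[3,5-dimethoxy-4-(triisopropylsilyloxy)phenyl]-3-[(triisopropylsilyloxy)methyl]-2,3-dihydro-1,4-benzodioxine-7-carboxylate | COc1cc([C@@H]2Oc3cc(C(=O)OC)cc(OC)c3O[C@H]2CO[Si](C(C)C)(C(C)C)C(C)C)cc(OC)c1O[Si](C(C)C)(C(C)C)C(C)C | intermediate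
15 | {(2S,3S)-5-methoxy-2-[3,5-dimethoxy-4-(triisopropylsilyloxy)phenyl]-3-[(triisopropylsilyloxy)methyl]-2,3-dihydro-1,4-benzodioxin-7-yl}methanol | COc1cc([C@@H]2Oc3cc(CO)cc(OC)c3O[C@H]2CO[Si](C(C)C)(C(C)C)C(C)C)cc(OC)c1O[Si](C(C)C)(C(C)C)C(C)C | intermediate
16 | (2S,3S)-5-methoxy-2-[3,5-dimethoxy-4-(triisopropylsilyloxy)phenyl]-3-[(triisopropylsilyloxy)methyl]-2,3-dihydro-1,4-benzodioxine-7-carbaldehyde | COc1cc([C@@H]2Oc3cc(C=O)cc(OC)c3O[C@H]2CO[Si](C(C)C)(C(C)C)C(C)C)cc(OC)c1O[Si](C(C)C)(C(C)C)C(C)C | intermediate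
17 | (triphenylphosphoranylidene)acetaldehyde | O=CC=P(c1ccccc1)(c1ccccc1)c1ccccc1 | starting material
18 | (E)-3-{(2S,3S)-5-methoxy-2-[3,5-dimethoxy-4-(triisopropylsilyloxy)phenyl]-3-[(triisopropylsilyloxy)methyl]-2,3-dihydro-1,4-benzodioxin-7-yl}prop-2-enal | COc1cc([C@@H]2Oc3cc(/C=C/C=O)cc(OC)c3O[C@H]2CO[Si](C(C)C)(C(C)C)C(C)C)cc(OC)c1O[Si](C(C)C)(C(C)C)C(C)C | intermediate
19 | bilagrewin | COc1cc([C@@H]2Oc3cc(/C=C/C=O)cc(OC)c3O[C@H]2CO)cc(OC)c1O | target

**Step count**
Total steps: 11. Longest linear sequence: 10 steps (steps 1, 2 and 4 to 11 from compound 1; step 3 is a one-step side branch).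

**Steps most likely to fail**

Step 7. Beta-hydride loss from the palladium-bound benzylic alkoxide could give the aryl ketone and the debrominated arene. Carbonate-induced loss of the phenolic silyl group could also open a quinone-methide path that scrambles C2. The fallback forms the O1–C2 bond instead of O1–C8a. It sets out from 13: Miyaura borylation (B2pin2, PdCl2(dppf), KOAc, dioxane, 80 °C) should give the aryl pinacol boronate F1. Oxidation with NaBO3·4H2O in THF/H2O should give the phenol F2. Catalytic TsOH in CH2Cl2 should then ionise the benzylic hydroxyl to the para-silyloxybenzyl cation, which the phenol captures reversibly. The trans ring is expected to be favoured under thermodynamic control by the C3 substituent, and the route is rejoined at 14.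

Step 4. The 2,6-disubstituted aryloxy group could slow enolisation or erode facial selectivity, and retro-aldol cleavage could occur on work-up. The fallback sets the two centres by catalyst-controlled reduction instead of an aldol and sets out from 8 and 5.
- Roskamp homologation of 8 (ethyl diazoacetate, SnCl2 cat., CH2Cl2) should give the beta-keto ester F3.
- NBS in MeCN should give the alpha-bromo beta-keto ester F4.
- Alkylation of phenol 5 (K2CO3, acetone) should give the racemic alpha-aryloxy beta-keto ester F5.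
- Asymmetric transfer hydrogenation with dynamic kinetic resolution (RuCl(p-cymene)[(R,R)-TsDPEN], HCO2H/Et3N) should give the syn (2R,3S) hydroxy ester F6. The catalyst antipode is assigned by analogy with acetophenone-type reductions and is to be chosen so that the (S)-carbinol results.
- NaBH4 in EtOH/THF at 0 °C should reduce the activated alpha-aryloxy ester selectively, beside the methyl benzoate, and rejoin the route at diol 12.

Step 10. Olefination of the electron-rich aldehyde could be slow, and the product enal could react again with the ylide to give a dienal. The fallback sets out from 16: Horner–Wadsworth–Emmons reaction (triethyl phosphonoacetate, NaH, THF, 0 °C) should give the E-cinnamate ester F7. DIBAL-H in CH2Cl2 at −78 °C should give the allylic alcohol F8, and MnO2 in CH2Cl2 should give the enal, rejoining the route at 18.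

**Further compounds**
F1 | step 7 | methyl 4-{[(1S,2S)-1-hydroxy-1-(3,5-dimethoxy-4-triisopropylsilyloxyphenyl)-3-(triisopropylsilyloxy)propan-2-yl]oxy}-3-methoxy-5-(4,4,5,5-tetramethyl-1,3,2-dioxaborolan-2-yl)benzoate | COc1cc([C@H](O)[C@H](CO[Si](C(C)C)(C(C)C)C(C)C)Oc2c(B3OC(C)(C)C(C)(C)O3)cc(C(=O)OC)cc2OC)cc(OC)c1O[Si](C(C)C)(C(C)C)C(C)C
F2 | step 7 | methyl 3-hydroxy-4-{[(1S,2S)-1-hydroxy-1-(3,5-dimethoxy-4-triisopropylsilyloxyphenyl)-3-(triisopropylsilyloxy)propan-2-yl]oxy}-5-methoxybenzoate | COc1cc([C@H](O)[C@H](CO[Si](C(C)C)(C(C)C)C(C)C)Oc2c(O)cc(C(=O)OC)cc2OC)cc(OC)c1O[Si](C(C)C)(C(C)C)C(C)C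
F3 | step 4 | ethyl 3-[3,5-dimethoxy-4-(triisopropylsilyloxy)phenyl]-3-oxopropanoate | CCOC(=O)CC(=O)c1cc(OC)c(O[Si](C(C)C)(C(C)C)C(C)C)c(OC)c1
F4 | step 4 | ethyl 2-bromo-3-[3,5-dimethoxy-4-(triisopropylsilyloxy)phenyl]-3-oxopropanoate (racemic) | CCOC(=O)C(Br)C(=O)c1cc(OC)c(O[Si](C(C)C)(C(C)C)C(C)C)c(OC)c1
F5 | step 4 | methyl 3-bromo-4-{[1-ethoxy-3-(3,5-dimethoxy-4-triisopropylsilyloxyphenyl)-1,3-dioxopropan-2-yl]oxy}-5-methoxybenzoate (racemic) | CCOC(=O)C(Oc1c(Br)cc(C(=O)OC)cc1OC)C(=O)c1cc(OC)c(O[Si](C(C)C)(C(C)C)C(C)C)c(OC)c1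
F6 | step 4 | methyl 3-bromo-4-{[(2R,3S)-1-ethoxy-3-hydroxy-3-(3,5-dimethoxy-4-triisopropylsilyloxyphenyl)-1-oxopropan-2-yl]oxy}-5-methoxybenzoate | COc1cc([C@H](O)[C@H](C(=O)OCC)Oc2c(Br)cc(C(=O)OC)cc2OC)cc(OC)c1O[Si](C(C)C)(C(C)C)C(C)C
F7 | step 10 | ethyl (E)-3-{(2S,3S)-5-methoxy-2-[3,5-dimethoxy-4-(triisopropylsilyloxy)phenyl]-3-[(triisopropylsilyloxy)methyl]-2,3-dihydro-1,4-benzodioxin-7-yl}prop-2-enoate | COc1cc([C@@H]2Oc3cc(/C=C/C(=O)OCC)cc(OC)c3O[C@H]2CO[Si](C(C)C)(C(C)C)C(C)C)cc(OC)c1O[Si](C(C)C)(C(C)C)C(C)C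
F8 | step 10 | (E)-3-{(2S,3S)-5-methoxy-2-[3,5-dimethoxy-4-(triisopropylsilyloxy)phenyl]-3-[(triisopropylsilyloxy)methyl]-2,3-dihydro-1,4-benzodioxin-7-yl}prop-2-en-1-ol | COc1cc([C@@H]2Oc3cc(/C=C/CO)cc(OC)c3O[C@H]2CO[Si](C(C)C)(C(C)C)C(C)C)cc(OC)c1O[Si](C(C)C)(C(C)C)C(C)C
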